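The plan cuts the maleimide ring (N-1, C-2=O, C-3=C-4, C-5=O) into an internal alkyne, an isocyanate and carbon monoxide. The tetrasubstituted C-3=C-4 bond with its aryl and benzyl arms is the alkyne. Because the O=C–N–C=O arc is locally symmetric, either alkyne orientation gives the same imide. One ruthenium-catalysed [2+2+1] cocyclisation thus forms two C–C bonds and one C–N bond and closes the heterocycle on the finished carbon skeleton. The precursor is a (3S)-chroman-7-yl-CH2–C≡C–aryl propyne. Its hydroxyls carry acid-labile masks (3-O-TBS, aryl O-tert-butyl), so they fall together with the N-dimethoxybenzyl group in one final acidolysis.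

Key step: step 9

Remark: chroman numbering is used (O-1, C-2 gem-dimethyl, C-3 carbinol, C-4 methylene). C-3 of the target is S (OH > C-2 > C-4 > H), the sense delivered by the (S,S)-salen catalyst in step 3.

Step 1
Reactants: 1 methyl 3-hydroxy-4-iodobenzoate; 2 2-methylbut-3-en-2-ol
Product: 3 methyl 3-hydroxy-4-[(1E)-3-hydroxy-3-methylbut-1-en-1-yl]benzoate
Conditions: Pd(OAc)2 (3 mol %), P(o-tol)3 (9 mol %), Et3N, MeCN, 80 °C
Reagents that add atoms: none
Why: Mizoroki–Heck reaction in which aryl–Pd adds to the unsubstituted alkene terminus and, since the carbinol carbon bears no hydrogen, β-hydride elimination can only give the conjugated E-styrene, with phenol, tertiary alcohol and ester tolerated.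

Step 2
Reactants: 3 methyl 3-hydroxy-4-[(1E)-3-hydroxy-3-methylbut-1-en-1-yl]benzoate
Product: 4 methyl 2,2-dimethyl-2H-chromene-7-carboxylate
Conditions: p-TsOH·H2O (5 mol %), toluene, 90 °C, Dean–Stark
Reagents that add atoms: none
Why: Acid-catalysed dehydrative cyclisation in which ionisation of the tertiary allylic alcohol gives an allyl cation/o-quinone methide whose former C=C bond can rotate, and capture of the tertiary terminus by the phenol oxygen (formally an oxa-6π electrocyclisation) closes the pyran with the only possible regiochemistry, ester at C-7.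

Step 3
Reactants: 4 methyl 2,2-dimethyl-2H-chromene-7-carboxylate
Product: 5 methyl (3S,4S)-3,4-epoxy-2,2-dimethylchroman-7-carboxylate (cis-fused oxirane)
Conditions: (S,S)-Jacobsen Mn(salen)Cl (3 mol %), 4-phenylpyridine N-oxide (20 mol %), aq NaOCl (pH 11.3), CH2Cl2, 0 °C
Reagents that add atoms: sodium hypochlorite, [Na+].[O-]Cl
Why: Jacobsen–Katsuki epoxidation, for which cis-locked 2,2-dimethylchromenes are the benchmark substrate class, so the (S,S)-salen oxo-manganese species selects the alkene face leading to the (3S,4S)-oxirane and the catalyst alone sets C-3 (C-4 is erased in step 4).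

Step 4
Reactants: 5 methyl (3S,4S)-3,4-epoxy-2,2-dimethylchroman-7-carboxylate
Product: 6 (3S)-7-(hydroxymethyl)-2,2-dimethylchroman-3-ol
Conditions: LiAlH4, THF, 0 °C to rt; Fieser work-up
Reagents that add atoms: none
Why: Hydride reduction in which SN2 delivery to the benzylic C-4 is favoured over the neopentyl C-3, so the C-3–O bond is never broken and C-3 stays S, while the ester is reduced to the benzylic alcohol in the same operation.

Step 5
Reactants: 6 (3S)-7-(hydroxymethyl)-2,2-dimethylchroman-3-ol
Product: 7 (3S)-7-(bromomethyl)-2,2-dimethylchroman-3-ol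
Conditions: CBr4 (1.1 equiv), PPh3 (1.1 equiv), CH2Cl2, 0 °C
Reagents that add atoms: carbon tetrabromide, BrC(Br)(Br)Br
Why: Appel reaction in which only the primary benzylic alkoxyphosphonium ion can be displaced by bromide at 0 °C, whereas the secondary C-3 hydroxyl beside the quaternary C-2 resists SN2 attack and is returned unchanged.

Step 6
Reactants: 7 (3S)-7-(bromomethyl)-2,2-dimethylchroman-3-ol
Product: 8 (3S)-7-(bromomethyl)-3-(tert-butyldimethylsilyloxy)-2,2-dimethylchroman
Conditions: TBSOTf, 2,6-lutidine, CH2Cl2, 0 °C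
Reagents that add atoms: tert-butyldimethylsilyl triflate, CC(C)(C)[Si](C)(C)OS(=O)(=O)C(F)(F)F
Why: Silyl ether formation with the reactive triflate overcomes the hindrance at O-3, and the non-nucleophilic 2,6-lutidine does not quaternise with the benzylic bromide.

Step 7
Reactants: 9 4-tert-butoxybenzaldehyde
Product: 10 1-tert-butoxy-4-ethynylbenzene
Conditions: Ohira–Bestmann reagent, K2CO3, MeOH, rt
Reagents that add atoms: dimethyl (1-diazo-2-oxopropyl)phosphonate, CC(=O)C(=[N+]=[N-])P(=O)(OC)OC
Why: Seyferth–Gilbert homologation (Ohira–Bestmann variant) in which methanolysis frees the diazomethylphosphonate anion, which olefinates the aldehyde, and loss of N2 with a 1,2-hydrogen shift gives the terminal alkyne, the tert-butyl ether being inert to K2CO3/MeOH.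

Step 8
Reactants: 10 1-tert-butoxy-4-ethynylbenzene; 8 (3S)-7-(bromomethyl)-3-(tert-butyldimethylsilyloxy)-2,2-dimethylchroman
Product: 13 (3S)-7-[3-(4-tert-butoxyphenyl)prop-2-yn-1-yl]-3-(tert-butyldimethylsilyloxy)-2,2-dimethylchroman, via lithium acetylide 11 (not isolated), via alkynylzinc bromide 12 (not isolated)
Conditions: 10, n-BuLi, THF, −78 °C; ZnBr2, −78 to 0 °C; then 8, PdCl2(DPEphos) (3 mol %), THF, 23 °C
Reagents that add atoms: none
Why: Negishi coupling of an alkynylzinc with a benzylic bromide (oxidative addition of C–Br, transmetalation, reductive elimination) runs at room temperature without free base, so the doubly activated CH2 of the 1,3-diarylpropyne is not isomerised to the allene and both ethers survive.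

Step 9
Reactants: 13 (3S)-7-[3-(4-tert-butoxyphenyl)prop-2-yn-1-yl]-3-(tert-butyldimethylsilyloxy)-2,2-dimethylchroman; 14 2,4-dimethoxybenzyl isocyanate
Product: 15 N-(2,4-dimethoxybenzyl)-3-(4-tert-butoxyphenyl)-4-{[(3S)-3-(tert-butyldimethylsilyloxy)-2,2-dimethylchroman-7-yl]methyl}maleimide
Conditions: Ru3(CO)12 (5 mol %), CO (1–3 atm), 14 (1.5 equiv), mesitylene, 130 °C
Reagents that add atoms: carbon monoxide, [C-]#[O+]
Why: Ru(0) released from Ru3(CO)12 should bind alkyne 13 and the C=N bond of 14 and couple them oxidatively to a five-membered azaruthenacycle (Ru–C(vinyl)=C–C(=O)–N), after which CO inserts into the Ru–C(vinyl) bond and acyl–nitrogen reductive elimination releases 15 and Ru(0). The closest known reaction type is the Ru3(CO)12-catalysed intermolecular [2+2+1] cocyclisation of internal alkynes, isocyanates and CO to polysubstituted maleimides, applied here to an aryl/benzyl alkyne and a benzylic isocyanate. The one ring formed, the five-membered imide, is closed by that final C(=O)–N reductive elimination from the six-membered acyl ruthenacycle, the two alkyne C–C(=O) bonds having been made in the two preceding events. No stereocentre is created, and C-3 is remote, bears no acidic hydrogen and stays S. No regioselectivity is required because C-2 and C-5 of the imide are interchangeable, so both alkyne orientations converge on 15. The step does need chemoselectivity over propargyl-to-allene isomerisation, alkyne oligomerisation and carbamate formation, and this is secured by the absence of any base or free OH (O-TBS, O-t-Bu), by the CO atmosphere and by the excess of 14.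

Step 10
Reactants: 15 N-(2,4-dimethoxybenzyl)-3-(4-tert-butoxyphenyl)-4-{[(3S)-3-(tert-butyldimethylsilyloxy)-2,2-dimethylchroman-7-yl]methyl}maleimide
Product: 17 asperimide C, via O-3 trifluoroacetate 16 (not isolated)
Conditions: TFA/anisole (4:1), 65 °C; evaporate; then THF/MeOH, sat. aq NaHCO3, rt
Reagents that add atoms: none
Why: Global SN1-type acidolysis in which hot trifluoroacetic acid ionises the N–CH2 bond of the electron-rich dimethoxybenzyl group (cation trapped by anisole in a Friedel–Crafts alkylation), expels isobutene from the aryl tert-butyl ether and solvolyses the silyl ether, while the C-3 hydroxyl is held as its trifluoroacetate, which shields the neighbouring C-2–O-1 bond from ionisation and is then hydrolysed by bicarbonate without touching the C-3–O bond, so C-3 stays S.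

Compound list
1 | methyl 3-hydroxy-4-iodobenzoate | COC(=O)c1ccc(I)c(O)c1 | starting material
2 | 2-methylbut-3-en-2-ol | CC(C)(O)C=C | starting material
3 | methyl 3-hydroxy-4-[(1E)-3-hydroxy-3-methylbut-1-en-1-yl]benzoate | COC(=O)c1ccc(/C=C/C(C)(C)O)c(O)c1 | intermediate
4 | methyl 2,2-dimethyl-2H-chromene-7-carboxylate | COC(=O)c1ccc2C=CC(C)(C)Oc2c1 | intermediate
5 | methyl (3S,4S)-3,4-epoxy-2,2-dimethylchroman-7-carboxylate | CC1(C)Oc2cc(C(=O)OC)ccc2[C@@H]3O[C@H]13 | intermediate
6 | (3S)-7-(hydroxymethyl)-2,2-dimethylchroman-3-ol | CC1(C)Oc2cc(CO)ccc2C[C@@H]1O | intermediate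
7 | (3S)-7-(bromomethyl)-2,2-dimethylchroman-3-ol | CC1(C)Oc2cc(CBr)ccc2C[C@@H]1O | intermediate
8 | (3S)-7-(bromomethyl)-3-(tert-butyldimethylsilyloxy)-2,2-dimethylchroman | CC1(C)Oc2cc(CBr)ccc2C[C@@H]1O[Si](C)(C)C(C)(C)C | intermediate
9 | 4-tert-butoxybenzaldehyde | CC(C)(C)Oc1ccc(C=O)cc1 | starting material
10 | 1-tert-butoxy-4-ethynylbenzene | CC(C)(C)Oc1ccc(C#C)cc1 | intermediate
11 | lithium (4-tert-butoxyphenyl)acetylide | [Li]C#Cc1ccc(OC(C)(C)C)cc1 | intermediate
12 | (4-tert-butoxyphenyl)ethynylzinc bromide | Br[Zn]C#Cc1ccc(OC(C)(C)C)cc1 | intermediate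
13 | (3S)-7-[3-(4-tert-butoxyphenyl)prop-2-yn-1-yl]-3-(tert-butyldimethylsilyloxy)-2,2-dimethylchroman | CC1(C)Oc2cc(CC#Cc3ccc(OC(C)(C)C)cc3)ccc2C[C@@H]1O[Si](C)(C)C(C)(C)C | intermediate
14 | 2,4-dimethoxybenzyl isocyanate | COc1ccc(CN=C=O)c(OC)c1 | starting material
15 | N-(2,4-dimethoxybenzyl)-3-(4-tert-butoxyphenyl)-4-{[(3S)-3-(tert-butyldimethylsilyloxy)-2,2-dimethylchroman-7-yl]methyl}maleimide | CC1(C)Oc2cc(CC3=C(c4ccc(OC(C)(C)C)cc4)C(=O)N(Cc4ccc(OC)cc4OC)C3=O)ccc2C[C@@H]1O[Si](C)(C)C(C)(C)C | intermediate
16 | asperimide C O-3 trifluoroacetate, (3S) | CC1(C)Oc2cc(CC3=C(c4ccc(O)cc4)C(=O)NC3=O)ccc2C[C@@H]1OC(=O)C(F)(F)F | intermediate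
17 | asperimide C, (3S) | CC1(C)Oc2cc(CC3=C(c4ccc(O)cc4)C(=O)NC3=O)ccc2C[C@@H]1O | target

Total steps: 10. Longest linear sequence: 9 steps (1–6, 8, 9, 10).

Steps most likely to fail

Step 9. At 130 °C, migration of the triple bond into the allene/diene manifold, alkyne oligomerisation or trimerisation of the isocyanate may outrun the cocyclisation.
- The fallback builds the same imide by cross-coupling on a preformed ring. It sets out from 8 and returns at 15.
- 2,3-Dibromomaleic anhydride is condensed with 2,4-dimethoxybenzylamine (AcOH, reflux) to N-(2,4-dimethoxybenzyl)-3,4-dibromomaleimide F1.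
- A Suzuki–Miyaura mono-arylation with 4-tert-butoxyphenylboronic acid (PdCl2(dppf), K2CO3, dioxane/H2O) gives 3-bromo-4-(4-tert-butoxyphenyl)-N-(2,4-dimethoxybenzyl)maleimide F2.
- Zinc insertion into 8 (Zn dust, LiCl, THF) gives the chroman-7-ylmethylzinc bromide F3.
- A Negishi coupling of F2 with F3 (Pd(PPh3)4, THF) delivers 15.

Step 10. N-Debenzylation of the imide may stay incomplete. The benzylic and tert-butyl cations may re-alkylate the electron-rich rings despite the scavenger, or prolonged hot acid may open the pyran.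
- The fallback exchanges the nitrogen instead of cleaving the N–C bond. It sets out from 15 and returns at 17.
- Saponification (KOH, EtOH/H2O, reflux) followed by acidification recloses the diacid to the 3-aryl-4-(chromanylmethyl)maleic anhydride F4.
- Hexamethyldisilazane/MeOH in DMF at rt converts it into the N–H maleimide still bearing both ethers F5.
- The two ethers are then removed under far milder acid (TFA/CH2Cl2, 0 °C to rt, bicarbonate work-up) to give 17.

Step 2. The cation/quinone methide manifold may oligomerise or stop at the diene instead of closing the pyran.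
- The fallback makes the ring by selenoetherification. It sets out from 1 and returns at 4.
- Linear-selective Suzuki–Miyaura prenylation with prenylboronic acid pinacol ester (PdCl2(dppf), K3PO4, THF/H2O) gives methyl 3-hydroxy-4-(3-methylbut-2-en-1-yl)benzoate F6.
- PhSeCl (CH2Cl2, −78 °C to rt) induces Markovnikov 6-endo closure to racemic methyl 2,2-dimethyl-3-(phenylselanyl)chroman-7-carboxylate F7.
- H2O2 (THF, 0 °C) oxidises it to the selenoxide F8, whose syn-elimination can only involve a C-4 hydrogen and gives 4.

Further compounds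
F1 | step 9 | N-(2,4-dimethoxybenzyl)-3,4-dibromomaleimide | O=C1C(Br)=C(Br)C(=O)N1Cc1ccc(OC)cc1OC
F2 | step 9 | 3-bromo-4-(4-tert-butoxyphenyl)-N-(2,4-dimethoxybenzyl)maleimide | O=C1C(Br)=C(c2ccc(OC(C)(C)C)cc2)C(=O)N1Cc1ccc(OC)cc1OC
F3 | step 9 | [(3S)-3-(tert-butyldimethylsilyloxy)-2,2-dimethylchroman-7-yl]methylzinc bromide | CC1(C)Oc2cc(C[Zn]Br)ccc2C[C@@H]1O[Si](C)(C)C(C)(C)C
F4 | step 10 | 3-(4-tert-butoxyphenyl)-4-{[(3S)-3-(tert-butyldimethylsilyloxy)-2,2-dimethylchroman-7-yl]methyl}maleic anhydride | CC1(C)Oc2cc(CC3=C(c4ccc(OC(C)(C)C)cc4)C(=O)OC3=O)ccc2C[C@@H]1O[Si](C)(C)C(C)(C)C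
F5 | step 10 | 3-(4-tert-butoxyphenyl)-4-{[(3S)-3-(tert-butyldimethylsilyloxy)-2,2-dimethylchroman-7-yl]methyl}-1H-maleimide | CC1(C)Oc2cc(CC3=C(c4ccc(OC(C)(C)C)cc4)C(=O)NC3=O)ccc2C[C@@H]1O[Si](C)(C)C(C)(C)C
F6 | step 2 | methyl 3-hydroxy-4-(3-methylbut-2-en-1-yl)benzoate | COC(=O)c1ccc(CC=C(C)C)c(O)c1
F7 | step 2 | methyl 2,2-dimethyl-3-(phenylselanyl)chroman-7-carboxylate (racemic) | COC(=O)c1ccc2CC([Se]c3ccccc3)C(C)(C)Oc2c1
F8 | step 2 | methyl 2,2-dimethyl-3-(phenylseleninyl)chroman-7-carboxylate (racemic) | COC(=O)c1ccc2CC([Se](=O)c3ccccc3)C(C)(C)Oc2c1
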